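**Plan**

1. Retrosynthesis (target locants: C1 = CMe2, C2 = CHBr, C5 = C=CH2, C6 = spiro carbon, C7 = CH2, C8 = CHCl, C9 = C(Me)Br). Cut the C5 methylidene back to a ketone, then C9–Br/C8–Cl back to a C8=C9 alkene. Cut C6–C7 by a Claisen retron, C1–C6 by a bromonium cyclisation, and C5–C6 and C3–C4 to reach two acyclic fragments.
2. Enabling feature: at the ketone/alkene stage C5(=O)–C6–C7–C8=C9 is a γ,δ-unsaturated ketone, and C9 is tied back to C6 by the C10–C11 bridge. Shifting the C6–C7 bond onto oxygen (C9–O–C5) gives a 2-methyl-2-vinyl-3,4-dihydro-2H-pyran fused to ring A.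
3. Forward: fragment A (prenol → bromochloride → Weinreb amide) and fragment B (linalool → iodo alcohol) are joined to an acyclic hydroxy ketone. The rings then arise in the order pyran (cyclodehydration), ring A (bromonium cyclisation onto the enol ether), ring B ([3,3] shift, pyran opens).
4. Finish: epoxide → chlorohydrin → tertiary bromide on ring B, then methylenation of the ring-A ketone.
5. Stereochemistry: C2 comes from a catalytic enantioselective bromochlorination. C6 comes from the linalool carbinol by 1,4-chirality transfer in the Claisen step. C8 and C9 follow from the spiro centre (epoxidation anti to the axial ring-A carbonyl carbon, trans-diaxial chloride opening, retention through chlorine participation).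

Key step: step 9

Assumption: (S)-(+)-linalool (coriandrol) is taken as a commercial material of high enantiomeric purity; the spiro centre inherits that purity.
Remark: locants in the plan are those of the target, (2R,6S,8R,9R)-2,9-dibromo-8-chloro-1,1,9-trimethyl-5-methylidenespiro[5.5]undecane; each intermediate is named with its own locants.

**Route**

Step 1
Reactants: 1 prenol (3-methylbut-2-en-1-ol)
Product: 2 (2R)-2-bromo-3-chloro-3-methylbutan-1-ol
Conditions: NBS, ClTi(OiPr)3, chiral tridentate Schiff-base diol ligand (20 mol%, enantiomer chosen for the 2R product), hexanes, −20 °C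
Reagents that add atoms: N-bromosuccinimide, O=C1CCC(=O)N1Br; chlorotitanium triisopropoxide, CC(C)O[Ti](Cl)(OC(C)C)OC(C)C
Why: Catalytic enantioselective bromochlorination of an allylic alcohol: the titanium-bound alkoxide is brominated inside the chiral ligand sphere and chloride is delivered from titanium anti to bromine at the distal tertiary carbon, so the ligand sets the single C–Br stereocentre as (R).

Step 2
Reactants: 2 (2R)-2-bromo-3-chloro-3-methylbutan-1-ol
Product: 3 (2R)-2-bromo-3-chloro-3-methylbutyl trifluoromethanesulfonate
Conditions: Tf2O, 2,6-lutidine, CH2Cl2, −78 °C; used cold and crude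
Reagents that add atoms: triflic anhydride, O=S(=O)(OS(=O)(=O)C(F)(F)F)C(F)(F)F
Why: O-sulfonylation of the primary alcohol gives a leaving group reactive enough for SN2 at a β-branched carbon at low temperature; the stereocentre is not involved.

Step 3
Reactants: 3 (2R)-2-bromo-3-chloro-3-methylbutyl trifluoromethanesulfonate; 4 N-methoxy-N-methylacetamide
Product: 6 (4R)-4-bromo-5-chloro-N-methoxy-N,5-dimethylhexanamide, via lithium enolate 5 (not isolated)
Conditions: 4, LiN(iPr)2, THF, −78 °C; then 3, −78 to −40 °C
Reagents that add atoms: none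
Why: SN2 alkylation of an amide enolate by a primary triflate; the low temperature and the very good leaving group should keep E2 and cyclopropane closure of the γ-bromo product in check, and the C–Br centre is only a spectator.

Step 4
Reactants: 7 (S)-(+)-linalool [(3S)-3,7-dimethylocta-1,6-dien-3-ol]
Product: 9 (4S)-4-methylhex-5-ene-1,4-diol, via ozonide 8 (not isolated)
Conditions: O3 (1.0 equiv, Sudan Red 7B end point), CH2Cl2, −78 °C; then NaBH4, MeOH, −78 °C to rt
Reagents that add atoms: ozone, [O-][O+]=O
Why: Ozonolysis with reductive work-up: the electron-rich trisubstituted alkene should react well ahead of the hindered monosubstituted vinyl group, and the carbinol stereocentre is untouched.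

Step 5
Reactants: 9 (4S)-4-methylhex-5-ene-1,4-diol
Product: 10 (3S)-6-iodo-3-methylhex-1-en-3-ol
Conditions: I2, PPh3, imidazole, CH2Cl2, 0 °C; used at once
Reagents that add atoms: iodine, [I][I]
Why: Appel-type iodination is selective for the primary hydroxyl because the tertiary allylic hydroxyl is too hindered to form the alkoxyphosphonium ion; the stereocentre is untouched.

Step 6
Reactants: 10 (3S)-6-iodo-3-methylhex-1-en-3-ol; 6 (4R)-4-bromo-5-chloro-N-methoxy-N,5-dimethylhexanamide
Product: 12 (3R,10S)-3-bromo-2-chloro-10-hydroxy-2,10-dimethyldodec-11-en-6-one, via dilithio reagent 11 (not isolated)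
Conditions: 10, t-BuLi (3.1 equiv), Et2O–pentane, −78 °C; then 6, −78 °C; H2O
Reagents that add atoms: none
Why: Lithium–iodine exchange (after O–H deprotonation) gives a primary alkyllithium that adds once to the Weinreb amide through the chelated tetrahedral intermediate (Weinreb ketone synthesis); at −78 °C the 5-hexenyl-type reagent should not cyclise, Li–Br exchange, E2 and α-deprotonation should be slow, and both stereocentres are remote.

Step 7
Reactants: 12 (3R,10S)-3-bromo-2-chloro-10-hydroxy-2,10-dimethyldodec-11-en-6-one
Product: 14 (2S)-6-[(3R)-3-bromo-4-chloro-4-methylpentyl]-2-ethenyl-2-methyl-3,4-dihydro-2H-pyran, via cyclic hemiketal 13 (not isolated)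
Conditions: PPTS (5 mol%), 4 Å MS, PhMe, 60 °C
Reagents that add atoms: none
Why: Acid-catalysed cyclodehydration: the δ-hydroxy ketone closes to the six-membered hemiketal and loses water through the oxocarbenium ion to the endocyclic enol ether (an exocyclic isomer equilibrates to it); the tertiary C–O bond carrying the stereocentre is never broken and the weak acid should leave the tertiary chloride intact.

Step 8
Reactants: 14 (2S)-6-[(3R)-3-bromo-4-chloro-4-methylpentyl]-2-ethenyl-2-methyl-3,4-dihydro-2H-pyran
Product: 17 (2S,6R)-6-bromo-2-ethenyl-2,5,5-trimethyl-3,4,5,6,7,8-hexahydro-2H-chromene, via bromonium ion 15 (not isolated), via oxocarbenium ion 16 (not isolated)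
Conditions: (CF3)2CHOH (0.01 M), 2,6-di-tert-butyl-4-methylpyridine (1.5 equiv), 0 °C to rt
Reagents that add atoms: none
Why: Solvolytic bromonium-initiated cation–olefin cyclisation: the tertiary C–Cl bond ionises with anchimeric help from the vicinal bromine, the enol ether β-carbon opens the bromonium ion at its tertiary carbon through a chair (6-endo), and the base deprotonates the oxocarbenium ion to the ring-fused enol ether; the C–Br bond is never broken, so the (R) centre is carried over, and the buffer keeps HCl from the enol ether.

Step 9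
Reactants: 17 (2S,6R)-6-bromo-2-ethenyl-2,5,5-trimethyl-3,4,5,6,7,8-hexahydro-2H-chromene
Product: 18 (4R,6R)-4-bromo-5,5,9-trimethylspiro[5.5]undec-8-en-1-one
Conditions: PhMe (0.02 M, degassed), N,O-bis(trimethylsilyl)acetamide (10 mol%), sealed silylated tube, 200–210 °C
Reagents that add atoms: none
Why: Thermal Claisen ([3,3]-sigmatropic) rearrangement of the allyl vinyl ether made up of O1–C2(CH=CH2) and C8a=C4a: the vinyl CH2 terminus bonds to the enol ether β-carbon C4a while the C2–O1 bond breaks, so C8a becomes the ring-A ketone and C2 the methyl-bearing alkene carbon of ring B. The closest known type is the Claisen rearrangement of 2-alkenyl-3,4-dihydro-2H-pyrans to 4-acylcyclohexenes, the formal enone–isoprene Diels–Alder adducts. Ring B is closed as a six-membered carbocycle through a boat-like six-centre transition state enforced by the pyran ring, which opens in the same event (pyran-to-cyclohexene ring switch). The spiro quaternary centre is set by C2: the vinyl group must sit pseudo-axial on one face of the planar enol ether and is delivered suprafacially to that face, so the (2S) carbinol configuration should be transferred fully to the (6R) spiro centre, independent of the C–Br centre. The step needs the concerted path to win over retro-hetero-Diels–Alder dissociation into exo-enone and isoprene and over acid-induced heterolysis of the tertiary allylic C–O bond; the intramolecular six-atom array, high dilution and neutral, acid-scavenged glass are meant to secure this. Formation of the C=O bond makes the step strongly exothermic, so the ketone should not revert.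

Step 10
Reactants: 18 (4R,6R)-4-bromo-5,5,9-trimethylspiro[5.5]undec-8-en-1-one
Product: 19 (1R,1'S,5R,6'R)-5-bromo-6,6,6'-trimethylspiro[cyclohexane-1,3'-[7]oxabicyclo[4.1.0]heptan]-2-one (epoxide oxygen anti to the ring-A carbonyl carbon)
Conditions: mCPBA, NaHCO3, CH2Cl2, 0 °C
Reagents that add atoms: 3-chloroperbenzoic acid, OOC(=O)c1cccc(Cl)c1
Why: Prilezhaev epoxidation of the trisubstituted alkene (faster than Baeyer–Villiger attack on the hindered ketone); in the favoured half-chair the CMe2 branch of the spiro carbon is equatorial and the ring-A carbonyl carbon axial, so the peracid should approach anti to that axial carbon, as with cyclohexenes bearing an axial homoallylic substituent.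

Step 11
Reactants: 19 (1R,1'S,5R,6'R)-5-bromo-6,6,6'-trimethylspiro[cyclohexane-1,3'-[7]oxabicyclo[4.1.0]heptan]-2-one
Product: 20 (4R,6R,8R,9R)-4-bromo-8-chloro-9-hydroxy-5,5,9-trimethylspiro[5.5]undecan-1-one
Conditions: LiCl, AcOH, THF, rt
Reagents that add atoms: lithium chloride, [Li+].[Cl-]
Why: SN2 epoxide opening under weakly acidic, nucleophilic conditions (Fürst–Plattner trans-diaxial rule): attack at the secondary carbon anti to oxygen is both the less hindered and the chair-forming mode, placing Cl axial on the face of the ring-A carbonyl carbon and leaving a tertiary axial alcohol.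

Step 12
Reactants: 20 (4R,6R,8R,9R)-4-bromo-8-chloro-9-hydroxy-5,5,9-trimethylspiro[5.5]undecan-1-one
Product: 22 (4R,6R,8R,9R)-4,9-dibromo-8-chloro-5,5,9-trimethylspiro[5.5]undecan-1-one, via chloronium ion 21 (not isolated)
Conditions: HBr (33% in AcOH, 3 equiv), LiBr, CH2Cl2, −20 to 0 °C
Reagents that add atoms: hydrogen bromide, Br
Why: SN1 substitution of the tertiary alcohol with neighbouring-group participation: the axial C–OH2+ bond ionises antiperiplanar to the axial C–Cl bond and bromide opens the chlorine-bridged cation at the tertiary carbon anti to chlorine (axial attack), i.e. with retention, giving the trans tertiary bromide/secondary chloride; the ketone and the secondary bromide are inert to HBr.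

Step 13
Reactants: 22 (4R,6R,8R,9R)-4,9-dibromo-8-chloro-5,5,9-trimethylspiro[5.5]undecan-1-one
Product: 23 (2R,6S,8R,9R)-2,9-dibromo-8-chloro-1,1,9-trimethyl-5-methylidenespiro[5.5]undecane
Conditions: Cp2Ti(μ-Cl)(μ-CH2)AlMe2 (Tebbe reagent), pyridine (cat.), THF–PhMe, −40 to 0 °C
Reagents that add atoms: Tebbe reagent, C[Al-]1(C)C[Ti]([Cl+]1)(C1C=CC=C1)C1C=CC=C1
Why: Tebbe methylenation via the titanium methylidene and an oxatitanacyclobutane: the reagent is non-basic, so the hindered ketone should be olefinated without E2 loss of HBr/HCl or the 1,3-elimination to a cyclopropane that an ylide could cause; no stereocentre is touched.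

**Compound list**

1 | prenol (3-methylbut-2-en-1-ol) | CC(C)=CCO | starting material
2 | (2R)-2-bromo-3-chloro-3-methylbutan-1-ol | OC[C@@H](Br)C(C)(C)Cl | intermediate
3 | (2R)-2-bromo-3-chloro-3-methylbutyl trifluoromethanesulfonate | FC(F)(F)S(=O)(=O)OC[C@@H](Br)C(C)(C)Cl | intermediate
4 | N-methoxy-N-methylacetamide | CC(=O)N(C)OC | starting material
5 | lithium enolate of N-methoxy-N-methylacetamide | [Li]OC(=C)N(C)OC | intermediate
6 | (4R)-4-bromo-5-chloro-N-methoxy-N,5-dimethylhexanamide | CON(C)C(=O)CC[C@@H](Br)C(C)(C)Cl | intermediate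
7 | (S)-(+)-linalool, (3S)-3,7-dimethylocta-1,6-dien-3-ol | C=C[C@@](C)(O)CCC=C(C)C | starting material
8 | ozonide of 7 at the trisubstituted alkene (3,3-dimethyl-1,2,4-trioxolane, mixture at the ring carbon) | C=C[C@@](C)(O)CCC1OOC(C)(C)O1 | intermediate
9 | (4S)-4-methylhex-5-ene-1,4-diol | C=C[C@@](C)(O)CCCO | intermediate
10 | (3S)-6-iodo-3-methylhex-1-en-3-ol | C=C[C@@](C)(O)CCCI | intermediate
11 | lithium (3S)-6-lithio-3-methylhex-1-en-3-olate | C=C[C@@](C)(O[Li])CCC[Li] | intermediate
12 | (3R,10S)-3-bromo-2-chloro-10-hydroxy-2,10-dimethyldodec-11-en-6-one | C=C[C@@](C)(O)CCCC(=O)CC[C@@H](Br)C(C)(C)Cl | intermediate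
13 | (6S)-2-[(3R)-3-bromo-4-chloro-4-methylpentyl]-6-ethenyl-6-methyloxan-2-ol (both C2 epimers) | C=C[C@]1(C)CCCC(O)(CC[C@@H](Br)C(C)(C)Cl)O1 | intermediate
14 | (2S)-6-[(3R)-3-bromo-4-chloro-4-methylpentyl]-2-ethenyl-2-methyl-3,4-dihydro-2H-pyran | C=C[C@]1(C)CCC=C(CC[C@@H](Br)C(C)(C)Cl)O1 | intermediate
15 | bromonium ion from 14 (Br bridging the former CHBr and CClMe2 carbons) | C=C[C@]1(C)CCC=C(CC[C@H]2[Br+]C2(C)C)O1 | intermediate
16 | bicyclic oxocarbenium ion (ring A closed, C4a–H epimers) | C=C[C@]1(C)CCC2C(=[O+]1)CC[C@@H](Br)C2(C)C | intermediate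
17 | (2S,6R)-6-bromo-2-ethenyl-2,5,5-trimethyl-3,4,5,6,7,8-hexahydro-2H-chromene | C=C[C@]1(C)CCC2=C(CC[C@@H](Br)C2(C)C)O1 | intermediate
18 | (4R,6R)-4-bromo-5,5,9-trimethylspiro[5.5]undec-8-en-1-one | O=C1CC[C@@H](Br)C(C)(C)[C@]12CCC(C)=CC2 | intermediate
19 | (1R,1'S,5R,6'R)-5-bromo-6,6,6'-trimethylspiro[cyclohexane-1,3'-[7]oxabicyclo[4.1.0]heptan]-2-one | O=C1CC[C@@H](Br)C(C)(C)[C@]12CC[C@@]3(C)O[C@H]3C2 | intermediate
20 | (4R,6R,8R,9R)-4-bromo-8-chloro-9-hydroxy-5,5,9-trimethylspiro[5.5]undecan-1-one | O=C1CC[C@@H](Br)C(C)(C)[C@]12CC[C@@](C)(O)[C@H](Cl)C2 | intermediate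
21 | chlorine-bridged cation from 20 (Cl on the face of the ring-A carbonyl carbon) | O=C1CC[C@@H](Br)C(C)(C)[C@]12CC[C@]3(C)[Cl+][C@@H]3C2 | intermediate
22 | (4R,6R,8R,9R)-4,9-dibromo-8-chloro-5,5,9-trimethylspiro[5.5]undecan-1-one | O=C1CC[C@@H](Br)C(C)(C)[C@]12CC[C@@](C)(Br)[C@H](Cl)C2 | intermediate
23 | (2R,6S,8R,9R)-2,9-dibromo-8-chloro-1,1,9-trimethyl-5-methylidenespiro[5.5]undecane | C=C1CC[C@@H](Br)C(C)(C)[C@]12CC[C@@](C)(Br)[C@H](Cl)C2 | target

**Count and risks**

Total steps: 13. Longest linear sequence: 11 (steps 1–3, then 6–13).

Steps most likely to fail: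

1. Step 9 (Claisen rearrangement). At about 200 °C the dihydropyran may undergo cycloreversion to exo-enone and isoprene and recombine without stereochemical memory. The tertiary allylic C–O bond may ionise on traces of acid, and HBr may be lost thermally; each would erode the chirality transfer or the mass balance. Fallback: set out from 17 and come back at 18 without any new compound, replacing the thermal concerted shift by a low-temperature, Lewis-acid-triggered O-to-C allyl transfer (Me2AlCl or MeAl(OAr)2 with Ar = 4-bromo-2,6-di-tert-butylphenyl, CH2Cl2, −78 °C). Here C–O ionisation to a tight allyl cation/aluminium enolate pair precedes C–C bond formation at the allyl terminus (organoaluminium-promoted Claisen chemistry), so neither heat nor a dissociative cycloreversion channel is involved.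

2. Step 8 (solvolytic bromonium cyclisation). The enol ether may be protonated or solvolysed in the ionising medium, the O-bound tertiary allylic carbon may ionise (loss of configuration at C2), or Br+ may be passed between molecules. Fallback: set out from 3 and come back at 18, closing ring A before any enol ether exists.
   - γ-Alkylation of the dianion of tert-butyl acetoacetate (NaH, then n-BuLi, THF, −78 °C) with 3 would give tert-butyl (6R)-6-bromo-7-chloro-7-methyl-3-oxooctanoate F1.
   - The same (CF3)2CHOH solvolysis on this acid-stable β-keto ester terminator would give tert-butyl (5R)-5-bromo-6,6-dimethyl-2-oxocyclohexane-1-carboxylate F2.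
   - CF3CO2H would free (5R)-5-bromo-6,6-dimethyl-2-oxocyclohexane-1-carboxylic acid F3.
   - Decarboxylative Mannich methylenation (aqueous CH2O, Et2NH) would give (4R)-4-bromo-3,3-dimethyl-2-methylidenecyclohexan-1-one F4.
   - A Diels–Alder reaction of F4 with isoprene (Me2AlCl, or a confined chiral imidodiphosphorimidate Brønsted acid if catalyst control of the spiro centre is needed) would give 18.

3. Step 3 (enolate alkylation). The basic amide enolate may cause E2 elimination of the β-bromo triflate, the product may be deprotonated and close to a cyclopropane (3-exo-tet on the γ-bromide), or the enolate may decompose. Fallback: set out from 3 and come back at 12, avoiding stabilised carbanions next to the halides.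
   - Copper-catalysed coupling of 3 with allylmagnesium chloride (Li2CuCl4 cat., THF, −78 °C) would give (5R)-5-bromo-6-chloro-6-methylhept-1-ene F5.
   - Ozonolysis (O3, CH2Cl2, −78 °C; PPh3) would give (4R)-4-bromo-5-chloro-5-methylhexanal F6.
   - Addition of the organocerium reagent made from 11 and CeCl3 (THF, −78 °C) would give (3R,10S)-3-bromo-2-chloro-2,10-dimethyldodec-11-ene-6,10-diol F7.
   - Dess–Martin oxidation of the secondary alcohol of F7 would return to 12.

Further compounds
F0 | step 9 | none | none
F1 | step 8 | tert-butyl (6R)-6-bromo-7-chloro-7-methyl-3-oxooctanoate | CC(C)(C)OC(=O)CC(=O)CC[C@@H](Br)C(C)(C)Cl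
F2 | step 8 | tert-butyl (5R)-5-bromo-6,6-dimethyl-2-oxocyclohexane-1-carboxylate (C1 epimers/enol) | CC(C)(C)OC(=O)C1C(=O)CC[C@@H](Br)C1(C)C
F3 | step 8 | (5R)-5-bromo-6,6-dimethyl-2-oxocyclohexane-1-carboxylic acid | OC(=O)C1C(=O)CC[C@@H](Br)C1(C)C
F4 | step 8 | (4R)-4-bromo-3,3-dimethyl-2-methylidenecyclohexan-1-one | C=C1C(=O)CC[C@@H](Br)C1(C)C
F5 | step 3 | (5R)-5-bromo-6-chloro-6-methylhept-1-ene | C=CCC[C@@H](Br)C(C)(C)Cl
F6 | step 3 | (4R)-4-bromo-5-chloro-5-methylhexanal | O=CCC[C@@H](Br)C(C)(C)Cl
F7 | step 3 | (3R,10S)-3-bromo-2-chloro-2,10-dimethyldodec-11-ene-6,10-diol (C6 epimers) | C=C[C@@](C)(O)CCCC(O)CC[C@@H](Br)C(C)(C)Cl
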